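**Plan**
Retrosynthesis: the biaryl bond is cut first (Suzuki–Miyaura) to two ortho-iodophenols that differ only in which ring of one doubly protected (−)-olivil carries iodine, so both halves come from one intermediate.
In that olivil a benzylic C–O bond absent from the target is put back between the hydroxymethyl oxygen and the benzyl carbon (a sacrificial second oxolane). Then the oxolane C2–C3 bond (OCH2 to carbinol carbon) is cut to an O-methyl group and a ring ketone, and after it the oxolanone O–C bond, the benzyl–carbonyl bond and the aldol bond.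
Forward: anti-aldol chain, sacrificial oxolan-3-one, target oxolane by Norrish–Yang photocyclisation, reductive opening of the sacrificial ring, iodination of either phenol, biaryl coupling, deprotection.
Enabling feature: ring oxygen O1 is β to carbinol carbon C3 and C2 is a bare CH2, so a C3 ketone has the hydrogens of an O1-methyl group at its δ position and no γ-hydrogen on that branch. The benzyl CH2 on C3 and the hydroxymethyl group on C4 are cis, so they can be tied through oxygen into a second five-membered ring whose cis fusion dictates the C3 configuration.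
Stereochemistry: C4 and C5 come from an auxiliary-controlled magnesium anti-aldol reaction, C3 from the ring fusion in the key step; the six centres of the dimer are two copies of this set.

Key step: step 10

Remark: step 3 is assumed to follow the chelated Z-enolate (boat) sense of induction; should it prove opposite, the enantiomeric auxiliary is used and nothing else changes.

**Step 1**
Reactants: 1 vanillin (4-hydroxy-3-methoxybenzaldehyde)
Product: 2 4-formyl-2-methoxyphenyl 4-methylbenzenesulfonate
Conditions: TsCl, Et3N, DMAP (cat.), CH2Cl2, 0 °C to rt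
Reagents that add atoms: 4-methylbenzenesulfonyl chloride, Cc1ccc(S(Cl)(=O)=O)cc1
Why: O-Sulfonylation of the phenol should be clean because the phenoxide is the only nucleophile, and the tosylate is chosen because it should survive the organometallic, photochemical and Lewis-acid steps and makes this ring electron-poor for the selectivity of step 11.

**Step 2**
Reactants: 3 (S)-4-benzyl-1,3-oxazolidin-2-one; 4 3-[(tert-butyldimethylsilyl)oxy]propanoic acid
Product: 6 (4S)-4-benzyl-3-{3-[(tert-butyldimethylsilyl)oxy]propanoyl}-1,3-oxazolidin-2-one, via mixed pivalic anhydride 5 (not isolated)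
Conditions: PivCl, Et3N, THF, −20 °C; then LiCl, 3, −20 °C to rt
Reagents that add atoms: pivaloyl chloride, CC(C)(C)C(Cl)=O (its atoms stay in intermediate 5 only)
Why: N-Acylation of the oxazolidinone by a mixed anhydride (LiCl/Et3N variant) should occur at the unhindered carbonyl of 5, the pivaloyl carbonyl being shielded by the tert-butyl group.

**Step 3**
Reactants: 6 (4S)-4-benzyl-3-{3-[(tert-butyldimethylsilyl)oxy]propanoyl}-1,3-oxazolidin-2-one; 2 4-formyl-2-methoxyphenyl 4-methylbenzenesulfonate
Product: 8 (4S)-4-benzyl-3-[(2R,3S)-2-{[(tert-butyldimethylsilyl)oxy]methyl}-3-hydroxy-3-(3-methoxy-4-tosyloxyphenyl)propanoyl]-1,3-oxazolidin-2-one, via trimethylsilyl ether 7 (not isolated)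
Conditions: MgCl2 (0.2 equiv), Et3N, TMSCl, EtOAc, rt; then TFA (cat.), MeOH, 0 °C
Reagents that add atoms: chlorotrimethylsilane, C[Si](C)(C)Cl (its atoms stay in intermediate 7 only)
Why: Evans magnesium chloride-catalysed anti-aldol reaction: the Mg-chelated Z-enolate of 6 should add to the non-enolisable aldehyde 2 through a boat transition state on the face opposite the benzyl group of the auxiliary, which sets the (2R,3S) anti pair (later C4 and C5 of the oxolane), silylation of the aldolate by TMSCl releasing the catalyst.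

**Step 4**
Reactants: 8 the aldol adduct of step 3
Product: 9 (2R,3S)-2-{[(tert-butyldimethylsilyl)oxy]methyl}-3-hydroxy-N-methoxy-3-(3-methoxy-4-tosyloxyphenyl)-N-methylpropanamide
Conditions: AlMe3, MeNHOMe·HCl, CH2Cl2, −10 to 0 °C
Reagents that add atoms: N,O-dimethylhydroxylamine hydrochloride, CNOC.Cl
Why: Weinreb amide formation by aluminium amide transamidation should occur at the exocyclic imide carbonyl, guided by the aluminium alkoxide of the free β-hydroxyl, without epimerisation of the α-centre.

**Step 5**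
Reactants: 9 the hydroxy Weinreb amide
Product: 10 (2R,3S)-2-{[(tert-butyldimethylsilyl)oxy]methyl}-N,3-dimethoxy-3-(3-methoxy-4-tosyloxyphenyl)-N-methylpropanamide
Conditions: Me3OBF4, 1,8-bis(dimethylamino)naphthalene, CH2Cl2, rt
Reagents that add atoms: trimethyloxonium tetrafluoroborate, C[O+](C)C.F[B-](F)(F)F
Why: O-Methylation with Meerwein's salt buffered by proton sponge (SN2 alkylation of the alcohol under non-basic conditions) should avoid the retro-aldol cleavage and epimerisation that alkoxide bases would cause, and it installs the carbon that becomes C2 of the oxolane.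

**Step 6**
Reactants: 11 [4-(benzyloxy)-3-methoxyphenyl]methanol
Product: 12 1-(benzyloxy)-4-(chloromethyl)-2-methoxybenzene
Conditions: SOCl2, CH2Cl2, 0 °C; used crude
Reagents that add atoms: thionyl chloride, O=S(Cl)Cl
Why: Deoxychlorination via the chlorosulfite should be fast for this electron-rich benzylic alcohol.

**Step 7**
Reactants: 10 the methyl ether Weinreb amide; 12 1-(benzyloxy)-4-(chloromethyl)-2-methoxybenzene
Product: 15 (3R,4S)-1-[4-(benzyloxy)-3-methoxyphenyl]-3-(hydroxymethyl)-4-methoxy-4-(3-methoxy-4-tosyloxyphenyl)butan-2-one, via benzylic Grignard reagent 13 (not isolated), via silyl ketone 14 (not isolated)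
Conditions: 12, Mg, THF, 0 °C; add to 10, THF, −20 to 0 °C; then 2 M HCl, MeOH, rt
Reagents that add atoms: magnesium, [Mg] (stays in intermediate 13 only)
Why: Weinreb ketone synthesis: the magnesium-chelated tetrahedral adduct of 13 should resist over-addition and enolisation until the methanolic HCl quench, which releases the benzyl ketone and cleaves the primary TBS ether while the aryl tosylate, the benzyl ether and the benzylic methyl ether on the electron-poor ring stay intact.

**Step 8**
Reactants: 15 the hydroxy benzyl ketone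
Product: 16 (3R,4S)-1-[4-(benzyloxy)-3-methoxyphenyl]-1-diazo-3-(hydroxymethyl)-4-methoxy-4-(3-methoxy-4-tosyloxyphenyl)butan-2-one
Conditions: 4-acetamidobenzenesulfonyl azide, DBU, MeCN, 0 °C to rt
Reagents that add atoms: 4-acetamidobenzenesulfonyl azide, CC(=O)Nc1ccc(S(=O)(=O)N=[N+]=[N-])cc1
Why: Regitz diazo transfer should take place only at the benzylic methylene, which is acidified by both the aryl group and the carbonyl and is deprotonated by DBU far more readily than the α-methine.

**Step 9**
Reactants: 16 the diazo ketone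
Product: 17 (2RS,4R)-2-[4-(benzyloxy)-3-methoxyphenyl]-4-[(S)-methoxy(3-methoxy-4-tosyloxyphenyl)methyl]oxolan-3-one
Conditions: Rh2(OAc)4 (1 mol%), CH2Cl2, rt
Reagents that add atoms: none
Why: Rhodium-carbenoid O–H insertion: the aryl keto carbenoid should be captured by the hydroxyl oxygen five atoms away much faster than it inserts into any C–H bond, closing the sacrificial oxolan-3-one, whose new C2 centre forms without control and is erased in step 11.

**Step 10**
Reactants: 17 the β-methoxy oxolan-3-one
Product: 18 (1S,2RS,5R,6S)-2-[4-(benzyloxy)-3-methoxyphenyl]-6-(3-methoxy-4-tosyloxyphenyl)-3,7-dioxabicyclo[3.3.0]octan-1-ol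
Conditions: hν (λ > 300 nm, medium-pressure Hg lamp, Pyrex), degassed benzene, 0.005 M, 20 °C
Reagents that add atoms: none
Why: n→π* excitation of the ring carbonyl should be followed by transfer of a hydrogen from the O-methyl group (δ to the carbonyl carbon, seven-membered transition state) to the carbonyl oxygen, and the resulting 1,5-biradical (hydroxy-bearing ring carbon and OCH2 radical) combines to form the C–C bond. The closest known reaction type is the Norrish–Yang photocyclisation of β-alkoxy ketones to oxolan-3-ols, which is known for 4-(alkoxyalkyl)-2-aryloxolan-3-ones giving 3,7-dioxabicyclo[3.3.0]octan-1-ols. The new oxolane (O7, C8, C1, C5, C6 of 18) closes by radical–radical combination across five atoms, a closure that carries no polar or Baldwin constraint. The one new stereocentre, carbinol carbon C1, is set by the existing ring: two fused five-membered rings can only be cis-fused, so the C1–C8 bond forms on the face of the side chain at C5, which puts the aryl-bearing C2 (the later benzyl carbon) cis and the hydroxyl trans to C4 (the later hydroxymethyl carbon), while C5 and C6 are untouched. The step needs δ-abstraction to win over other hydrogen abstractions and over α-cleavage: the γ-atom of the side chain is oxygen, ring hydrogens cannot reach the carbonyl oxygen, both phenols are masked and only the ketone absorbs above 300 nm. α-Cleavage can occur only towards the benzylic C2 of 17, and because the two radical ends stay joined through O1–C5–C4 they should reclose, which merely scrambles the sacrificial C2 centre.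

**Step 11**
Reactants: 18 the bicyclic alcohol
Product: 19 (3S,4R,5S)-3-[4-(benzyloxy)-3-methoxybenzyl]-4-(hydroxymethyl)-5-(3-methoxy-4-tosyloxyphenyl)oxolan-3-ol
Conditions: Et3SiH (10 equiv), BF3·OEt2 (3 equiv), CH2Cl2, −78 to −30 °C; then aq NaHCO3
Reagents that add atoms: none
Why: Ionic hydrogenation of a benzylic ether (SN1 ionisation, hydride capture): BF3 should ionise only the C2–O3 bond, whose cation is stabilised by the para-benzyloxy group, while the C6–O7 bond on the ring made electron-poor by the tosyloxy group stays closed, and Et3SiH turns C2 into the benzyl CH2 and frees the hydroxymethyl group without touching a stereocentre.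

**Step 12**
Reactants: 19 the benzyl/tosyl-protected olivil
Product: 20 (3S,4R,5S)-3-[4-(benzyloxy)-3-methoxybenzyl]-5-(4-hydroxy-3-methoxyphenyl)-4-(hydroxymethyl)oxolan-3-ol
Conditions: KOH, MeOH/H2O, 65 °C, N2
Reagents that add atoms: none
Why: Saponification of the aryl sulfonate by attack of hydroxide at sulfur should free only the phenol of the 5-aryl ring, the benzyl ether being stable to base.

**Step 13**
Reactants: 20 the 5-aryl phenol
Product: 21 (3S,4R,5S)-3-[4-(benzyloxy)-3-methoxybenzyl]-5-(4-hydroxy-3-iodo-5-methoxyphenyl)-4-(hydroxymethyl)oxolan-3-ol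
Conditions: I2, NaHCO3, THF/H2O, 0 °C to rt
Reagents that add atoms: iodine, II
Why: Electrophilic aromatic iodination of the phenoxide: under bicarbonate only the free phenol ring should react, at its single open ortho position (para is substituted), the benzyloxy ring being inert without acid or oxidant.

**Step 14**
Reactants: 19 the benzyl/tosyl-protected olivil
Product: 22 (3S,4R,5S)-3-(4-hydroxy-3-methoxybenzyl)-4-(hydroxymethyl)-5-(3-methoxy-4-tosyloxyphenyl)oxolan-3-ol
Conditions: H2 (1 atm), Pd/C, EtOAc, rt
Reagents that add atoms: none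
Why: Catalytic hydrogenolysis of the aryl benzyl ether should be much faster than cleavage of the oxolane benzylic C–O bond, which sits on the electron-poor tosyloxy ring.

**Step 15**
Reactants: 22 the benzyl-ring phenol
Product: 23 (3S,4R,5S)-3-(4-hydroxy-3-iodo-5-methoxybenzyl)-4-(hydroxymethyl)-5-(3-methoxy-4-tosyloxyphenyl)oxolan-3-ol
Conditions: I2, NaHCO3, THF/H2O, 0 °C to rt
Reagents that add atoms: iodine, II
Why: Electrophilic aromatic iodination of the phenoxide should again take the single open ortho position of the free phenol ring, the tosyloxy ring being deactivated.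

**Step 16**
Reactants: 21 the 5-aryl iodophenol; 23 the benzyl-ring iodophenol
Product: 25 5,5'-linked dimer: position 5 of the 5-aryl ring of 20 joined to position 5 of the benzyl ring of 22 (benzyl ether and tosylate kept), via pinacol boronate 24 (not isolated)
Conditions: 21, B2pin2, Pd(dppf)Cl2 (5 mol%), KOAc, 1,4-dioxane, 85 °C; then 23, aq K3PO4, 90 °C
Reagents that add atoms: bis(pinacolato)diboron, CC1(C)OB(B2OC(C)(C)C(C)(C)O2)OC1(C)C (its atoms stay in intermediate 24 only)
Why: One-pot Miyaura borylation and Suzuki–Miyaura cross-coupling: zerovalent palladium should insert into the C–I bond of 21 and take boron from B2pin2, and boronate 24 should then couple with iodide 23 ortho to both hydroxyls, the aryl tosylate being inert to this catalyst and the biaryl having only two ortho substituents and hence no stable stereoaxis.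

**Step 17**
Reactants: 25 the benzyl/tosyl-protected dimer
Product: 26 mono-benzyl ether of the target (benzyl on the phenol of the benzyl ring of the unit joined through its 5-aryl ring)
Conditions: KOH, MeOH/H2O, 65 °C, N2
Reagents that add atoms: none
Why: Saponification of the remaining aryl tosylate by hydroxide at sulfur should leave the benzyl ether, the oxolanes and the alcohols untouched.

**Step 18**
Reactants: 26 the mono-benzyl ether
Product: 27 CNP0269573.1 (target)
Conditions: H2 (1 atm), Pd/C, EtOAc/MeOH, rt, stopped at full conversion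
Reagents that add atoms: none
Why: Catalytic hydrogenolysis of the last aryl benzyl ether in a non-acidic medium should outpace cleavage of the two oxolane benzylic C–O bonds and gives the target with all six centres as set.

**Compound list**
1 | vanillin | COc1cc(C=O)ccc1O | starting material
2 | 4-formyl-2-methoxyphenyl 4-methylbenzenesulfonate | COc1cc(C=O)ccc1OS(=O)(=O)c1ccc(C)cc1 | intermediate
3 | (S)-4-benzyl-1,3-oxazolidin-2-one | O=C1N[C@@H](Cc2ccccc2)CO1 | starting material
4 | 3-[(tert-butyldimethylsilyl)oxy]propanoic acid | CC(C)(C)[Si](C)(C)OCCC(=O)O | starting material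
5 | mixed anhydride of 4 with pivalic acid | CC(C)(C)C(=O)OC(=O)CCO[Si](C)(C)C(C)(C)C | intermediate
6 | (4S)-4-benzyl-3-{3-[(tert-butyldimethylsilyl)oxy]propanoyl}-1,3-oxazolidin-2-one | O=C1OC[C@H](Cc2ccccc2)N1C(=O)CCO[Si](C)(C)C(C)(C)C | intermediate
7 | trimethylsilyl ether of 8 | O=C1OC[C@H](Cc2ccccc2)N1C(=O)[C@H](CO[Si](C)(C)C(C)(C)C)[C@H](O[Si](C)(C)C)c3ccc(OS(=O)(=O)c4ccc(C)cc4)c(OC)c3 | intermediate
8 | (4S)-4-benzyl-3-[(2R,3S)-2-{[(tert-butyldimethylsilyl)oxy]methyl}-3-hydroxy-3-(3-methoxy-4-tosyloxyphenyl)propanoyl]-1,3-oxazolidin-2-one | O=C1OC[C@H](Cc2ccccc2)N1C(=O)[C@H](CO[Si](C)(C)C(C)(C)C)[C@H](O)c3ccc(OS(=O)(=O)c4ccc(C)cc4)c(OC)c3 | intermediate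
9 | (2R,3S)-2-{[(tert-butyldimethylsilyl)oxy]methyl}-3-hydroxy-N-methoxy-3-(3-methoxy-4-tosyloxyphenyl)-N-methylpropanamide | CON(C)C(=O)[C@H](CO[Si](C)(C)C(C)(C)C)[C@H](O)c1ccc(OS(=O)(=O)c2ccc(C)cc2)c(OC)c1 | intermediate
10 | (2R,3S)-2-{[(tert-butyldimethylsilyl)oxy]methyl}-N,3-dimethoxy-3-(3-methoxy-4-tosyloxyphenyl)-N-methylpropanamide | CON(C)C(=O)[C@H](CO[Si](C)(C)C(C)(C)C)[C@H](OC)c1ccc(OS(=O)(=O)c2ccc(C)cc2)c(OC)c1 | intermediate
11 | [4-(benzyloxy)-3-methoxyphenyl]methanol | COc1cc(CO)ccc1OCc1ccccc1 | starting material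
12 | 1-(benzyloxy)-4-(chloromethyl)-2-methoxybenzene | COc1cc(CCl)ccc1OCc1ccccc1 | intermediate
13 | [4-(benzyloxy)-3-methoxybenzyl]magnesium chloride | COc1cc(C[Mg]Cl)ccc1OCc1ccccc1 | intermediate
14 | (3R,4S)-1-[4-(benzyloxy)-3-methoxyphenyl]-3-{[(tert-butyldimethylsilyl)oxy]methyl}-4-methoxy-4-(3-methoxy-4-tosyloxyphenyl)butan-2-one | COc1cc(CC(=O)[C@H](CO[Si](C)(C)C(C)(C)C)[C@H](OC)c2ccc(OS(=O)(=O)c3ccc(C)cc3)c(OC)c2)ccc1OCc1ccccc1 | intermediate
15 | (3R,4S)-1-[4-(benzyloxy)-3-methoxyphenyl]-3-(hydroxymethyl)-4-methoxy-4-(3-methoxy-4-tosyloxyphenyl)butan-2-one | COc1cc(CC(=O)[C@H](CO)[C@H](OC)c2ccc(OS(=O)(=O)c3ccc(C)cc3)c(OC)c2)ccc1OCc1ccccc1 | intermediate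
16 | (3R,4S)-1-[4-(benzyloxy)-3-methoxyphenyl]-1-diazo-3-(hydroxymethyl)-4-methoxy-4-(3-methoxy-4-tosyloxyphenyl)butan-2-one | COc1cc(C(=[N+]=[N-])C(=O)[C@H](CO)[C@H](OC)c2ccc(OS(=O)(=O)c3ccc(C)cc3)c(OC)c2)ccc1OCc1ccccc1 | intermediate
17 | (2RS,4R)-2-[4-(benzyloxy)-3-methoxyphenyl]-4-[(S)-methoxy(3-methoxy-4-tosyloxyphenyl)methyl]oxolan-3-one | COc1cc(C3C(=O)[C@@H]([C@H](OC)c4ccc(OS(=O)(=O)c5ccc(C)cc5)c(OC)c4)CO3)ccc1OCc1ccccc1 | intermediate
18 | (1S,2RS,5R,6S)-2-[4-(benzyloxy)-3-methoxyphenyl]-6-(3-methoxy-4-tosyloxyphenyl)-3,7-dioxabicyclo[3.3.0]octan-1-ol | COc1cc(C3[C@@]2(O)CO[C@H](c4ccc(OS(=O)(=O)c5ccc(C)cc5)c(OC)c4)[C@H]2CO3)ccc1OCc1ccccc1 | intermediate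
19 | (3S,4R,5S)-3-[4-(benzyloxy)-3-methoxybenzyl]-4-(hydroxymethyl)-5-(3-methoxy-4-tosyloxyphenyl)oxolan-3-ol | COc1cc(C[C@@]2(O)CO[C@H](c3ccc(OS(=O)(=O)c4ccc(C)cc4)c(OC)c3)[C@H]2CO)ccc1OCc1ccccc1 | intermediate
20 | (3S,4R,5S)-3-[4-(benzyloxy)-3-methoxybenzyl]-5-(4-hydroxy-3-methoxyphenyl)-4-(hydroxymethyl)oxolan-3-ol | COc1cc(C[C@@]2(O)CO[C@H](c3ccc(O)c(OC)c3)[C@H]2CO)ccc1OCc1ccccc1 | intermediate
21 | (3S,4R,5S)-3-[4-(benzyloxy)-3-methoxybenzyl]-5-(4-hydroxy-3-iodo-5-methoxyphenyl)-4-(hydroxymethyl)oxolan-3-ol | COc1cc(C[C@@]2(O)CO[C@H](c3cc(I)c(O)c(OC)c3)[C@H]2CO)ccc1OCc1ccccc1 | intermediate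
22 | (3S,4R,5S)-3-(4-hydroxy-3-methoxybenzyl)-4-(hydroxymethyl)-5-(3-methoxy-4-tosyloxyphenyl)oxolan-3-ol | COc1cc(C[C@@]2(O)CO[C@H](c3ccc(OS(=O)(=O)c4ccc(C)cc4)c(OC)c3)[C@H]2CO)ccc1O | intermediate
23 | (3S,4R,5S)-3-(4-hydroxy-3-iodo-5-methoxybenzyl)-4-(hydroxymethyl)-5-(3-methoxy-4-tosyloxyphenyl)oxolan-3-ol | COc1cc(C[C@@]2(O)CO[C@H](c3ccc(OS(=O)(=O)c4ccc(C)cc4)c(OC)c3)[C@H]2CO)cc(I)c1O | intermediate
24 | pinacol boronate of 21 (boron in place of iodine) | COc1cc(C[C@@]2(O)CO[C@H](c3cc(B4OC(C)(C)C(C)(C)O4)c(O)c(OC)c3)[C@H]2CO)ccc1OCc1ccccc1 | intermediate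
25 | benzyl/tosyl-protected dimer (5-aryl ring of 20 joined to benzyl ring of 22) | COc1cc(C[C@@]2(O)CO[C@H](c3cc(OC)c(O)c(-c4cc(C[C@@]5(O)CO[C@H](c6ccc(OS(=O)(=O)c7ccc(C)cc7)c(OC)c6)[C@H]5CO)cc(OC)c4O)c3)[C@H]2CO)ccc1OCc1ccccc1 | intermediate
26 | mono-benzyl ether of the target | COc1cc(C[C@@]2(O)CO[C@H](c3cc(OC)c(O)c(-c4cc(C[C@@]5(O)CO[C@H](c6ccc(O)c(OC)c6)[C@H]5CO)cc(OC)c4O)c3)[C@H]2CO)ccc1OCc1ccccc1 | intermediate
27 | CNP0269573.1 | COc1cc(C[C@@]2(O)CO[C@H](c3cc(OC)c(O)c(-c4cc(C[C@@]5(O)CO[C@H](c6ccc(O)c(OC)c6)[C@H]5CO)cc(OC)c4O)c3)[C@H]2CO)ccc1O | target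

**Count and risks**
Total steps: 18. Longest linear sequence: 14 steps (2, 3, 4, 5, 7, 8, 9, 10, 11, 12, 13, 16, 17, 18).

Step 10. α-Cleavage of the excited α-aryl-α-alkoxy ketone on its benzylic side may outrun abstraction of the primary methoxy hydrogen, so that disproportionation and decarbonylation of the acyl/benzyl biradical consume the ketone before the 1,5-biradical forms. The fallback changes the hydrogen donor from a methyl ether to a methoxymethyl ether, whose O–CH2–O hydrogens are weaker, and removes the extra methoxy group reductively; it sets out from compound 9 and returns at compound 19. MOMCl and iPr2NEt should give the methoxymethyl ether F1. Grignard reagent 13 should give the silyl ketone F2, and HF·pyridine the hydroxy ketone F3. Diazo transfer as in step 8 should give the diazo ketone F4, and Rh2(OAc)4 the oxolanone F5. Irradiation as in step 10 should give the bicyclic methyl acetal F6. Et3SiH/BF3·OEt2 as in step 11 should then reduce the anomeric methoxy group through the oxocarbenium ion and open the sacrificial ring in the same operation, giving 19.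

Step 11. Ionisation next to the tertiary carbinol may be followed by a semipinacol 1,2-shift to the benzylic cation, or hydride capture may be slow enough for the other benzylic C–O bond to ionise as well. The fallback replaces cationic reduction by heterogeneous hydrogenolysis; it sets out from compound 18 and returns at compounds 22 and 19. H2 over Pd/C in EtOAc/EtOH should first remove the aryl benzyl group to give the phenol F7, whose para-hydroxybenzylic C–O bond should then be cleaved on the catalyst in preference to that on the tosyloxy ring, giving 22 directly. Material for the other branch returns to 19 by benzylation of the single phenol of 22 (BnBr, K2CO3, acetone).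

Step 16. Protodeboronation of the electron-rich ortho-hydroxyarylboronate under aqueous base, and homocoupling of either iodide in the one-pot sequence, may erode the cross-coupling. The fallback uses tin in place of boron under base-free conditions; it sets out from compound 21 and returns at compound 25. Me3SnSnMe3 with Pd(PPh3)4 in toluene should give the arylstannane F8, which is isolated, and Stille coupling with 23 (Pd(PPh3)4, CuI, CsF, DMF) should give 25.

**Further compounds**
F1 | step 10 | methoxymethyl ether of 9 | CON(C)C(=O)[C@H](CO[Si](C)(C)C(C)(C)C)[C@H](OCOC)c1ccc(OS(=O)(=O)c2ccc(C)cc2)c(OC)c1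
F2 | step 10 | silyl ketone (14 with methoxymethoxy in place of methoxy) | COc1cc(CC(=O)[C@H](CO[Si](C)(C)C(C)(C)C)[C@H](OCOC)c2ccc(OS(=O)(=O)c3ccc(C)cc3)c(OC)c2)ccc1OCc1ccccc1
F3 | step 10 | hydroxy ketone (15 with methoxymethoxy in place of methoxy) | COc1cc(CC(=O)[C@H](CO)[C@H](OCOC)c2ccc(OS(=O)(=O)c3ccc(C)cc3)c(OC)c2)ccc1OCc1ccccc1
F4 | step 10 | diazo ketone (16 with methoxymethoxy in place of methoxy) | COc1cc(C(=[N+]=[N-])C(=O)[C@H](CO)[C@H](OCOC)c2ccc(OS(=O)(=O)c3ccc(C)cc3)c(OC)c2)ccc1OCc1ccccc1
F5 | step 10 | oxolanone (17 with methoxymethoxy in place of methoxy) | COc1cc(C3C(=O)[C@@H]([C@H](OCOC)c4ccc(OS(=O)(=O)c5ccc(C)cc5)c(OC)c4)CO3)ccc1OCc1ccccc1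
F6 | step 10 | bicyclic methyl acetal (8-methoxy derivative of 18, mixture at C2 and C8) | COc1cc(C3[C@@]2(O)C(OC)O[C@H](c4ccc(OS(=O)(=O)c5ccc(C)cc5)c(OC)c4)[C@H]2CO3)ccc1OCc1ccccc1
F7 | step 11 | phenol (18 without its benzyl group) | COc1cc(C3[C@@]2(O)CO[C@H](c4ccc(OS(=O)(=O)c5ccc(C)cc5)c(OC)c4)[C@H]2CO3)ccc1O
F8 | step 16 | arylstannane (21 with trimethylstannyl in place of iodine) | COc1cc(C[C@@]2(O)CO[C@H](c3cc([Sn](C)(C)C)c(O)c(OC)c3)[C@H]2CO)ccc1OCc1ccccc1
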